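**Retrosynthetic overview**
- Target ⇒ global O-dealkylation of a penta-O-benzyl, mono-O-methyl precursor (last step, no skeletal change).
- Flavanone C2–C1' bond ⇒ rhodium-catalysed enantioselective 1,4-addition of a biaryl boronic acid to 5,7-bis(benzyloxy)chromone; this sets 2S, and flavanone rings A and C arrive preformed as the chromone.
- Boronic acid ⇒ aryl bromide ⇒ key biaryl bond C5'(ring B)–C6(flavone): the o-quinone monoketal of 4-bromoguaiacol, in which the phenol ortho carbon is electrophilic, is attacked by C6 of 7,3',4'-tri-O-benzylluteolin. Both carbons are nucleophilic in the parent phenols.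
- Ring order: luteolin rings bought intact → biaryl bond → chromone ring C of the second unit closed separately → C2–aryl bond and stereocentre → deprotection.

Assumption: luteolin, 4-bromo-2-methoxyphenol and 1-[2,4-bis(benzyloxy)-6-hydroxyphenyl]ethanone are bought as catalogue chemicals; the biaryl axis is taken as freely rotating, since no atropisomer is specified.

**Route**

Step 1
Reactants: 1 luteolin; 2 benzyl bromide
Product: 3 7-(benzyloxy)-2-[3,4-bis(benzyloxy)phenyl]-5-hydroxy-4H-chromen-4-one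
Conditions: BnBr (3.3 equiv), K2CO3, DMF, 25 °C, 16 h
Reagents that add atoms: benzyl bromide, BrCc1ccccc1
Why: Williamson ether synthesis alkylates the 7-, 3'- and 4'-hydroxyls while the 5-OH, hydrogen-bonded to the C4 carbonyl, stays free, and this free 5-OH is what steers the next step to C6.

Step 2
Reactants: 4 4-bromo-2-methoxyphenol; 5 methanol; 3 7-(benzyloxy)-2-[3,4-bis(benzyloxy)phenyl]-5-hydroxy-4H-chromen-4-one
Product: 7 7-(benzyloxy)-2-[3,4-bis(benzyloxy)phenyl]-6-(5-bromo-2-hydroxy-3-methoxyphenyl)-5-hydroxy-4H-chromen-4-one, via 4-bromo-6,6-dimethoxycyclohexa-2,4-dien-1-one 6 (not isolated)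
Conditions: PhI(OAc)2 (1.1 equiv), MeOH, 0 °C, 15 min; evaporate cold; then 3 (0.8 equiv), C6F5CO2H (20 mol%), (CF3)2CHOH–CH2Cl2 4:1, 0 °C to rt
Reagents that add atoms: methanol, CO (one of the two ketal methoxy groups of 6, statistically the original or the new one, remains as the aryl methyl ether of 7)
Why: Proposed new method: oxidative dearomatisation of 4 gives the bromo-substituted masked o-benzoquinone 6 (the 4-bromo group suppresses the usual Diels–Alder self-dimerisation), and acid in the fluoroalcohol ionises the ketal to a 2-methoxyphenoxonium (enolonium-type) ion whose para position is blocked by Br, so C6 of 3 (ortho to the chelated 5-OH, the site where 5-hydroxy-7-alkoxyflavones are halogenated) attacks the carbon alpha to the dienone carbonyl and tautomerisation rearomatises to the biaryl; the closest known reaction type is the Brønsted-acid-catalysed coupling of p-quinone monoacetals with arenes and phenols in fluoroalcohols (Kita-type coupling), here extended to an o-quinone monoketal and a flavone nucleophile.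

Step 3
Reactants: 7 7-(benzyloxy)-2-[3,4-bis(benzyloxy)phenyl]-6-(5-bromo-2-hydroxy-3-methoxyphenyl)-5-hydroxy-4H-chromen-4-one; 8 tetrahydroxydiboron
Product: 9 {3-[7-(benzyloxy)-2-(3,4-bis(benzyloxy)phenyl)-5-hydroxy-4-oxo-4H-chromen-6-yl]-4-hydroxy-5-methoxyphenyl}boronic acid
Conditions: B2(OH)4 (3 equiv), Pd(2'-aminobiphenyl-2-yl)(XPhos)Cl (2 mol%), XPhos (4 mol%), KOAc (3 equiv), EtOH–THF, 80 °C
Reagents that add atoms: tetrahydroxydiboron, OB(O)B(O)O
Why: Miyaura-type borylation of the unhindered aryl bromide gives the free boronic acid directly, and KOAc is too weak a base to disturb the phenols, the benzyl ethers or the flavone.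

Step 4
Reactants: 10 1-[2,4-bis(benzyloxy)-6-hydroxyphenyl]ethanone; 11 N,N-dimethylformamide dimethyl acetal
Product: 13 5,7-bis(benzyloxy)-4H-chromen-4-one, via enaminone 12 (not isolated)
Conditions: Me2NCH(OMe)2, toluene, 100 °C; then AcOH, 80 °C
Reagents that add atoms: N,N-dimethylformamide dimethyl acetal, COC(OC)N(C)C
Why: Condensation of the methyl ketone with the amide acetal gives the enaminone, and acid-promoted addition–elimination by the ortho phenol (loss of dimethylamine) closes the pyranone ring in a standard enaminone chromone synthesis.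

Step 5
Reactants: 9 {3-[7-(benzyloxy)-2-(3,4-bis(benzyloxy)phenyl)-5-hydroxy-4-oxo-4H-chromen-6-yl]-4-hydroxy-5-methoxyphenyl}boronic acid; 13 5,7-bis(benzyloxy)-4H-chromen-4-one
Product: 14 (2S)-5,7-bis(benzyloxy)-2-{3-[7-(benzyloxy)-2-(3,4-bis(benzyloxy)phenyl)-5-hydroxy-4-oxo-4H-chromen-6-yl]-4-hydroxy-5-methoxyphenyl}-2,3-dihydro-4H-chromen-4-one
Conditions: [Rh(OH)(cod)]2 (2.5 mol%), (S)-MeO-F12-BIPHEP (5.5 mol%), 13 (2 equiv), toluene–H2O 10:1, 30 °C
Reagents that add atoms: none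
Why: Hayashi–Miyaura asymmetric 1,4-addition, in which the aryl–rhodium species on the electron-poor (S)-bisphosphine inserts the chromone C2=C3 bond from one face (the same facial sense as (S)-BINAP with cyclohexenone, which corresponds to 2S here) under base-free conditions that avoid ring opening of the flavanone, while the 2-aryl-substituted C2=C3 bond of the flavone unit is too hindered to compete.

Step 6
Reactants: 14 (2S)-5,7-bis(benzyloxy)-2-{3-[7-(benzyloxy)-2-(3,4-bis(benzyloxy)phenyl)-5-hydroxy-4-oxo-4H-chromen-6-yl]-4-hydroxy-5-methoxyphenyl}-2,3-dihydro-4H-chromen-4-one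
Product: 15 (2S)-2-{3-[2-(3,4-dihydroxyphenyl)-5,7-dihydroxy-4-oxo-4H-chromen-6-yl]-4,5-dihydroxyphenyl}-5,7-dihydroxy-2,3-dihydro-4H-chromen-4-one
Conditions: BBr3 (15 equiv), C6HMe5 (10 equiv), CH2Cl2, −78 to 0 °C; MeOH quench
Reagents that add atoms: none
Why: Lewis-acid ether cleavage removes the five benzyl groups at low temperature (benzyl cations trapped by pentamethylbenzene) and the single methyl ether, whose cleavage is assisted by the neighbouring free 4'-OH through a cyclic borate, while the low temperature limits ring opening at the C2 stereocentre.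

**Compound list**

1 | luteolin | O=c1cc(-c2ccc(O)c(O)c2)oc2cc(O)cc(O)c12 | starting material
2 | benzyl bromide | BrCc1ccccc1 | starting material
3 | 7-(benzyloxy)-2-[3,4-bis(benzyloxy)phenyl]-5-hydroxy-4H-chromen-4-one | O=c1cc(-c2ccc(OCc3ccccc3)c(OCc3ccccc3)c2)oc2cc(OCc3ccccc3)cc(O)c12 | intermediate
4 | 4-bromo-2-methoxyphenol | COc1cc(Br)ccc1O | starting material
5 | methanol | CO | starting material
6 | 4-bromo-6,6-dimethoxycyclohexa-2,4-dien-1-one | COC1(OC)C=C(Br)C=CC1=O | intermediate (not isolated)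
7 | 7-(benzyloxy)-2-[3,4-bis(benzyloxy)phenyl]-6-(5-bromo-2-hydroxy-3-methoxyphenyl)-5-hydroxy-4H-chromen-4-one | O=c1cc(-c2ccc(OCc3ccccc3)c(OCc3ccccc3)c2)oc2cc(OCc3ccccc3)c(-c3cc(Br)cc(OC)c3O)c(O)c12 | intermediate
8 | tetrahydroxydiboron | OB(O)B(O)O | starting material
9 | {3-[7-(benzyloxy)-2-(3,4-bis(benzyloxy)phenyl)-5-hydroxy-4-oxo-4H-chromen-6-yl]-4-hydroxy-5-methoxyphenyl}boronic acid | O=c1cc(-c2ccc(OCc3ccccc3)c(OCc3ccccc3)c2)oc2cc(OCc3ccccc3)c(-c3cc(B(O)O)cc(OC)c3O)c(O)c12 | intermediate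
10 | 1-[2,4-bis(benzyloxy)-6-hydroxyphenyl]ethanone | CC(=O)c1c(O)cc(OCc2ccccc2)cc1OCc1ccccc1 | starting material
11 | N,N-dimethylformamide dimethyl acetal | COC(OC)N(C)C | starting material
12 | (E)-1-[2,4-bis(benzyloxy)-6-hydroxyphenyl]-3-(dimethylamino)prop-2-en-1-one | CN(C)/C=C/C(=O)c1c(O)cc(OCc2ccccc2)cc1OCc1ccccc1 | intermediate (not isolated)
13 | 5,7-bis(benzyloxy)-4H-chromen-4-one | O=c1ccoc2cc(OCc3ccccc3)cc(OCc3ccccc3)c12 | intermediate
14 | (2S)-5,7-bis(benzyloxy)-2-{3-[7-(benzyloxy)-2-(3,4-bis(benzyloxy)phenyl)-5-hydroxy-4-oxo-4H-chromen-6-yl]-4-hydroxy-5-methoxyphenyl}-2,3-dihydro-4H-chromen-4-one | O=C1C[C@@H](c2cc(OC)c(O)c(-c3c(O)c4c(=O)cc(-c5ccc(OCc6ccccc6)c(OCc6ccccc6)c5)oc4cc3OCc3ccccc3)c2)Oc2cc(OCc3ccccc3)cc(OCc3ccccc3)c21 | intermediate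
15 | (2S)-2-{3-[2-(3,4-dihydroxyphenyl)-5,7-dihydroxy-4-oxo-4H-chromen-6-yl]-4,5-dihydroxyphenyl}-5,7-dihydroxy-2,3-dihydro-4H-chromen-4-one | O=C1C[C@@H](c2cc(O)c(O)c(-c3c(O)cc4oc(-c5ccc(O)c(O)c5)cc(=O)c4c3O)c2)Oc2cc(O)cc(O)c21 | target

**Totals and risks**

Total step count: 6. Longest linear sequence: 5 (steps 1, 2, 3, 5, 6); the chromone branch (step 4) joins at step 5.

Steps most likely to fail:

1. Step 2 (biaryl coupling). The flavone ring A is only moderately nucleophilic, C8 (or C3) may compete with C6, and the ketal may be attacked at the enone beta carbon instead. The fallback sets out from 3 and comes back at 7. Iodinate 3 at C6 with BnMe3N+ ICl2−/CaCO3 in CH2Cl2–MeOH to give 7-(benzyloxy)-2-[3,4-bis(benzyloxy)phenyl]-5-hydroxy-6-iodo-4H-chromen-4-one F1. Exchange iodine for tin with Bu3SnSnBu3 and Pd(PPh3)4 in toluene at 100 °C to give 7-(benzyloxy)-2-[3,4-bis(benzyloxy)phenyl]-5-hydroxy-6-(tributylstannyl)-4H-chromen-4-one F2. Then treat F2 with preformed, isolated 6 and BF3·OEt2 in CH2Cl2 at −40 °C; ipso-destannylation fixes the site of bond formation and makes the arene a much better nucleophile, giving 7.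

2. Step 5 (asymmetric 1,4-addition). The large, phenol-bearing boronic acid 9 may protodeboronate faster than it adds to the electron-rich chromone, and the sense of induction must be confirmed on the first run (CD or chiral HPLC; the (R)-ligand is used if 2R is found). The fallback sets out from 13 and comes back at 14 by reversing the order of events. Add commercial (4-hydroxy-3-methoxyphenyl)boronic acid, which can be used in excess, to 13 under the same rhodium catalysis to give (2S)-5,7-bis(benzyloxy)-2-(4-hydroxy-3-methoxyphenyl)-2,3-dihydro-4H-chromen-4-one F3. Oxidise F3 with PhI(OAc)2 in MeOH at −20 °C to (2S)-5,7-bis(benzyloxy)-2-(3,3-dimethoxy-4-oxocyclohexa-1,5-dien-1-yl)-2,3-dihydro-4H-chromen-4-one F4. Couple F4 with 3 under the acid/fluoroalcohol conditions of step 2 to give 14 directly, bypassing 7 and 9.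

3. Step 6 (global deprotection). BBr3 may open ring C of the flavanone reversibly and erode the 2S configuration, or C-benzylate the phloroglucinol rings. The fallback sets out from 7 and comes back at 15; it removes the methyl ether before the stereocentre exists. Treat 7 with BBr3/C6HMe5 to give 6-(5-bromo-2,3-dihydroxyphenyl)-2-(3,4-dihydroxyphenyl)-5,7-dihydroxy-4H-chromen-4-one F5. Re-benzylate with BnBr/K2CO3 in DMF (the chelated 5-OH stays free) to give 7-(benzyloxy)-6-[2,3-bis(benzyloxy)-5-bromophenyl]-2-[3,4-bis(benzyloxy)phenyl]-5-hydroxy-4H-chromen-4-one F6. Borylate as in step 3 to give {3-[7-(benzyloxy)-2-(3,4-bis(benzyloxy)phenyl)-5-hydroxy-4-oxo-4H-chromen-6-yl]-4,5-bis(benzyloxy)phenyl}boronic acid F7. Add F7 to 13 as in step 5 to give (2S)-5,7-bis(benzyloxy)-2-{3-[7-(benzyloxy)-2-(3,4-bis(benzyloxy)phenyl)-5-hydroxy-4-oxo-4H-chromen-6-yl]-4,5-bis(benzyloxy)phenyl}-2,3-dihydro-4H-chromen-4-one F8. Finish with neutral hydrogenolysis (H2, 1 atm, Pd/C, EtOAc–MeOH, rt) to give 15.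

**Further compounds**

F1 | step 2 | 7-(benzyloxy)-2-[3,4-bis(benzyloxy)phenyl]-5-hydroxy-6-iodo-4H-chromen-4-one | O=c1cc(-c2ccc(OCc3ccccc3)c(OCc3ccccc3)c2)oc2cc(OCc3ccccc3)c(I)c(O)c12
F2 | step 2 | 7-(benzyloxy)-2-[3,4-bis(benzyloxy)phenyl]-5-hydroxy-6-(tributylstannyl)-4H-chromen-4-one | O=c1cc(-c2ccc(OCc3ccccc3)c(OCc3ccccc3)c2)oc2cc(OCc3ccccc3)c([Sn](CCCC)(CCCC)CCCC)c(O)c12
F3 | step 5 | (2S)-5,7-bis(benzyloxy)-2-(4-hydroxy-3-methoxyphenyl)-2,3-dihydro-4H-chromen-4-one | O=C1C[C@@H](c2ccc(O)c(OC)c2)Oc2cc(OCc3ccccc3)cc(OCc3ccccc3)c21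
F4 | step 5 | (2S)-5,7-bis(benzyloxy)-2-(3,3-dimethoxy-4-oxocyclohexa-1,5-dien-1-yl)-2,3-dihydro-4H-chromen-4-one | O=C1C[C@@H](C2=CC(OC)(OC)C(=O)C=C2)Oc2cc(OCc3ccccc3)cc(OCc3ccccc3)c21
F5 | step 6 | 6-(5-bromo-2,3-dihydroxyphenyl)-2-(3,4-dihydroxyphenyl)-5,7-dihydroxy-4H-chromen-4-one | O=c1cc(-c2ccc(O)c(O)c2)oc2cc(O)c(-c3cc(Br)cc(O)c3O)c(O)c12
F6 | step 6 | 7-(benzyloxy)-6-[2,3-bis(benzyloxy)-5-bromophenyl]-2-[3,4-bis(benzyloxy)phenyl]-5-hydroxy-4H-chromen-4-one | O=c1cc(-c2ccc(OCc3ccccc3)c(OCc3ccccc3)c2)oc2cc(OCc3ccccc3)c(-c3cc(Br)cc(OCc4ccccc4)c3OCc3ccccc3)c(O)c12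
F7 | step 6 | {3-[7-(benzyloxy)-2-(3,4-bis(benzyloxy)phenyl)-5-hydroxy-4-oxo-4H-chromen-6-yl]-4,5-bis(benzyloxy)phenyl}boronic acid | O=c1cc(-c2ccc(OCc3ccccc3)c(OCc3ccccc3)c2)oc2cc(OCc3ccccc3)c(-c3cc(B(O)O)cc(OCc4ccccc4)c3OCc3ccccc3)c(O)c12
F8 | step 6 | (2S)-5,7-bis(benzyloxy)-2-{3-[7-(benzyloxy)-2-(3,4-bis(benzyloxy)phenyl)-5-hydroxy-4-oxo-4H-chromen-6-yl]-4,5-bis(benzyloxy)phenyl}-2,3-dihydro-4H-chromen-4-one | O=C1C[C@@H](c2cc(OCc3ccccc3)c(OCc3ccccc3)c(-c3c(O)c4c(=O)cc(-c5ccc(OCc6ccccc6)c(OCc6ccccc6)c5)oc4cc3OCc3ccccc3)c2)Oc2cc(OCc3ccccc3)cc(OCc3ccccc3)c21
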